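**Retrosynthetic overview**

1. C11–C12 cut: the target comes from a 3β-acetoxy-9α,11-spiro-epoxide plus α-methylene-γ-butyrolactone; one redox-neutral cobalt-catalysed radical coupling forms the bond and the endocyclic butenolide alkene (new method).
2. The epoxide comes from the 9(11)-methylene decalin, and that from the 3β-hydroxy-8α-methyl-9-decalone (Wittig; α-face epoxidation sets C9).
3. The decalone comes from a bicyclic enone β-keto ester by one Birch reductive double methylation (C4 gem-dimethyl, trans ring fusion, C8 methyl), then C3 reduction and dealkoxycarbonylation.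
4. Ring B of that β-keto ester comes from a one-carbon ring expansion (diazoacetate insertion with 1,2-shift of C7) of a Hajos–Parrish-type hydrindenedione; this is the key step.
5. The hydrindenedione comes from 2-methylcyclopentane-1,3-dione and ethyl vinyl ketone (asymmetric annulation sets C10). Ring order: A, five-membered proto-B, expansion to B, butenolide ring brought in intact last.

Assumption: positions are given in labdane numbering (C3 acetoxy carbon, C4 gem-dimethyl, C5/C10 ring fusion, C8 methyl-bearing carbon, C9 tertiary carbinol, C11–C16 side chain; β = face of the C10 methyl). The given SMILES is read as 3β-OAc, 5α-H, 8α-Me, 9α-OH, 10β-Me, i.e. (3S,5S,8R,9R,10S).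

**Route**

Step 1
Reactants: 1 2-methylcyclopentane-1,3-dione; 2 ethyl vinyl ketone (pent-1-en-3-one)
Product: 4 (7aS)-4,7a-dimethyl-2,3,7,7a-tetrahydro-1H-indene-1,5(6H)-dione, via triketone 3 (not isolated)
Conditions: 2 (1.3 equiv), Et3N (5 mol%), MeCN, 60 °C; then L-phenylalanine (1.0 equiv), 1 M HClO4 (0.4 equiv), 80 °C; recrystallise to ≥98% ee
Reagents that add atoms: none
Why: Michael addition followed by the amino-acid-catalysed Hajos–Parrish–Eder–Sauer–Wiechert aldol condensation (Robinson-type annulation), in which the L-phenylalanine enamine differentiates the two enantiotopic ring carbonyls and sets the quaternary C10 as S.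

Step 2
Reactants: 4 (7aS)-4,7a-dimethyl-2,3,7,7a-tetrahydro-1H-indene-1,5(6H)-dione
Product: 5 ethyl (8aS)-5,8a-dimethyl-1,6-dioxo-1,2,3,4,6,7,8,8a-octahydronaphthalene-2-carboxylate
Conditions: N2CHCO2Et (1.5 equiv), BF3·OEt2 (1.2 equiv, promoter), CH2Cl2, 0 °C → rt
Reagents that add atoms: ethyl diazoacetate, CCOC(=O)C=[N+]=[N-]
Why: Lewis-acid-promoted diazoacetate homologation (Tiffeneau–Demjanov-type ring expansion) in which the diazo carbon adds to the activated saturated cyclopentanone (the conjugated C3 carbonyl is inert) and loss of N2 drives the 1,2-shift of the less substituted α-methylene C7 rather than the quaternary C10, as in the D-homoannulation of 17-keto steroids, so the inserted carbon becomes C8 of a six-membered β-keto ester.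

Step 3
Reactants: 5 ethyl (8aS)-5,8a-dimethyl-1,6-dioxo-1,2,3,4,6,7,8,8a-octahydronaphthalene-2-carboxylate
Product: 7 ethyl (4aS,8aS)-2,5,5,8a-tetramethyl-1,6-dioxodecahydronaphthalene-2-carboxylate, via dilithium bis-enolate 6 (not isolated)
Conditions: Li (≈2.5 equiv, to persistent blue), NH3(l)/THF, −78 °C, no added proton donor; then MeI (6 equiv), −78 °C → rt
Reagents that add atoms: iodomethane, CI
Why: Stork-type Birch reductive alkylation in which the β-keto ester, ionised to its enolate in ammonia, masks C9 against reduction and against attack by C5 (no cyclopropanol) and supplies the proton delivered axially to C5 (trans-decalin, 5α-H), after which the bis-enolate is C-methylated at C4 (gem-dimethyl) and at C8 (configuration immaterial, reset in step 4).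

Step 4
Reactants: 7 ethyl (4aS,8aS)-2,5,5,8a-tetramethyl-1,6-dioxodecahydronaphthalene-2-carboxylate
Product: 9 (2R,4aS,6S,8aS)-6-hydroxy-2,5,5,8a-tetramethyloctahydronaphthalen-1(2H)-one, via hydroxy keto ester 8 (not isolated)
Conditions: NaBH4, EtOH, 0 °C; aqueous work-up, crude; then LiCl, DMSO, H2O (2 equiv), 150 °C
Reagents that add atoms: none
Why: Chemoselective hydride reduction then Krapcho dealkoxycarbonylation, in which NaBH4 attacks only the C3 ketone (C9 lies between two quaternary carbons) along the axial α trajectory opposite the axial 4β-methyl to give the equatorial 3β-alcohol, and chloride-induced loss of EtCl and CO2 with protonation under equilibrating conditions leaves the C8 methyl equatorial (8α, anti to the C10 methyl).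

Step 5
Reactants: 9 (2R,4aS,6S,8aS)-6-hydroxy-2,5,5,8a-tetramethyloctahydronaphthalen-1(2H)-one
Product: 10 (2S,4aS,6R,8aR)-1,1,4a,6-tetramethyl-5-methylidenedecahydronaphthalen-2-ol
Conditions: Ph3PCH3Br (4 equiv), KOtBu (4 equiv), toluene, 100 °C
Reagents that add atoms: methyltriphenylphosphonium bromide, C[P+](c1ccccc1)(c1ccccc1)c1ccccc1.[Br-]
Why: Wittig methylenation under Fitjer-type forcing conditions suited to hindered enolisable ketones, where the C3 alkoxide is inert and any enolisation at C8 only returns the thermodynamically preferred 8α-methyl ketone, so C8 is unchanged.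

Step 6
Reactants: 10 (2S,4aS,6R,8aR)-1,1,4a,6-tetramethyl-5-methylidenedecahydronaphthalen-2-ol
Product: 12 (1'R,2'R,4a'S,6'S,8a'S)-2',5',5',8a'-tetramethyloctahydro-2'H-spiro[oxirane-2,1'-naphthalen]-6'-yl acetate, via alkene acetate 11 (not isolated)
Conditions: Ac2O, pyridine, DMAP (cat.), CH2Cl2, rt; aqueous wash; then m-CPBA, NaHCO3, CH2Cl2, 0 °C
Reagents that add atoms: acetic anhydride, CC(=O)OC(C)=O; m-CPBA, OOC(=O)c1cccc(Cl)c1
Why: DMAP-catalysed acetylation followed by Prilezhaev epoxidation, in which the peracid adds to the exocyclic 1,1-disubstituted alkene from the α face, anti to the axial C10 methyl, so the oxygen becomes axial (9α) and C11 equatorial (9β), which sets C9.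

Step 7
Reactants: 12 (1'R,2'R,4a'S,6'S,8a'S)-2',5',5',8a'-tetramethyloctahydro-2'H-spiro[oxirane-2,1'-naphthalen]-6'-yl acetate; 13 α-methylene-γ-butyrolactone
Product: 14 (2S,4aS,5R,6R,8aS)-5-hydroxy-1,1,4a,6-tetramethyl-5-[2-(2-oxo-2,5-dihydrofuran-3-yl)ethyl]decahydronaphthalen-2-yl acetate
Conditions: 13 (3 equiv), Co(dmgH)2(py)Cl (10 mol%), Zn (20 mol%), LiI (30 mol%), 2,6-lutidinium triflate (30 mol%), MeCN, blue LEDs (450 nm), 25 °C
Reagents that add atoms: none
Why: Proposed new method: cobaloxime(I), formed from the precatalyst and catalytic Zn, opens the spiro-epoxide at the C11 methylene (directly or via the iodohydrin formed reversibly with LiI) to a β-hydroxyalkyl–Co(III) species that has no β-hydrogen (C9 is fully substituted) and so can only homolyse under blue light to the primary C11 radical; this adds to the exocyclic CH2 of 13 to form the C11–C12 bond, the tertiary α-lactone radical is dehydrogenated by Co(II) at the ring C14–H (reversible Co–H re-addition funnels alkene isomers to the more stable endocyclic butenolide), and the Co(III)–H returns its proton to the C9 oxygen and regenerates Co(I), so the coupling is redox-neutral and C9 keeps the configuration set in step 6 because its C–O bond is never broken; the closest known reaction types are vitamin-B12/cobaloxime-mediated epoxide opening with Giese trapping and cobalt-mediated radical Heck-type (catalytic chain transfer) dehydrogenation, which have not been combined on an epoxide/α-methylene lactone pair.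

**Compound list**

1 | 2-methylcyclopentane-1,3-dione | CC1C(=O)CCC1=O | starting material
2 | ethyl vinyl ketone (pent-1-en-3-one) | CCC(=O)C=C | starting material
3 | 2-methyl-2-(3-oxopentyl)cyclopentane-1,3-dione (triketone) | CCC(=O)CCC1(C)C(=O)CCC1=O | intermediate
4 | (7aS)-4,7a-dimethyl-2,3,7,7a-tetrahydro-1H-indene-1,5(6H)-dione | O=C1CC[C@@]2(C)C(=C1C)CCC2=O | intermediate
5 | ethyl (8aS)-5,8a-dimethyl-1,6-dioxo-1,2,3,4,6,7,8,8a-octahydronaphthalene-2-carboxylate (C8 epimers/enol) | O=C1CC[C@@]2(C)C(=C1C)CCC(C(=O)OCC)C2=O | intermediate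
6 | dilithium bis-enolate of the trans-fused keto ester (C3–OLi with C3=C4; C9–OLi with C8=C9; 5α-H) | CC1=C(O[Li])CC[C@@]2(C)[C@H]1CCC(C(=O)OCC)=C2O[Li] | intermediate
7 | ethyl (4aS,8aS)-2,5,5,8a-tetramethyl-1,6-dioxodecahydronaphthalene-2-carboxylate (C8 epimers) | O=C1CC[C@@]2(C)[C@@H](CCC(C)(C(=O)OCC)C2=O)C1(C)C | intermediate
8 | ethyl (4aS,6S,8aS)-6-hydroxy-2,5,5,8a-tetramethyl-1-oxodecahydronaphthalene-2-carboxylate (C8 epimers) | O[C@H]1CC[C@@]2(C)[C@@H](CCC(C)(C(=O)OCC)C2=O)C1(C)C | intermediate
9 | (2R,4aS,6S,8aS)-6-hydroxy-2,5,5,8a-tetramethyloctahydronaphthalen-1(2H)-one (3β-OH, 8α-Me, 9-ketone) | O[C@H]1CC[C@@]2(C)[C@@H](CC[C@@H](C)C2=O)C1(C)C | intermediate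
10 | (2S,4aS,6R,8aR)-1,1,4a,6-tetramethyl-5-methylidenedecahydronaphthalen-2-ol | O[C@H]1CC[C@@]2(C)[C@@H](CC[C@@H](C)C2=C)C1(C)C | intermediate
11 | (2S,4aS,6R,8aR)-1,1,4a,6-tetramethyl-5-methylidenedecahydronaphthalen-2-yl acetate | CC(=O)O[C@H]1CC[C@@]2(C)[C@@H](CC[C@@H](C)C2=C)C1(C)C | intermediate
12 | (1'R,2'R,4a'S,6'S,8a'S)-2',5',5',8a'-tetramethyloctahydro-2'H-spiro[oxirane-2,1'-naphthalen]-6'-yl acetate (3β-acetoxy-9α,11-epoxide) | CC(=O)O[C@H]1CC[C@@]2(C)[C@@H](CC[C@@H](C)[C@]2(O3)C3)C1(C)C | intermediate
13 | α-methylene-γ-butyrolactone (3-methylidenedihydrofuran-2(3H)-one) | C=C1CCOC1=O | starting material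
14 | (2S,4aS,5R,6R,8aS)-5-hydroxy-1,1,4a,6-tetramethyl-5-[2-(2-oxo-2,5-dihydrofuran-3-yl)ethyl]decahydronaphthalen-2-yl acetate (CNP0117645.1) | CC(=O)O[C@H]1CC[C@@]2(C)[C@@H](CC[C@@H](C)[C@]2(O)CCC2=CCOC2=O)C1(C)C | target

**Step count and risks**

Total step count: 7. Longest linear sequence: 7 steps (1 → 14); 13 enters in the last step.

Steps most likely to fail:

Step 7 (new cobalt coupling). The hindered epoxide may open slowly, the β-hydroxyalkyl cobalt species may lose oxygen back to alkene 11, 13 may oligomerise, or the alkene may end up in the wrong position. The fallback uses known chemistry only; it sets out from 10 and comes back at 14. Alcohol 10 is epoxidised without prior acetylation (m-CPBA, NaHCO3, CH2Cl2, 0 °C) to the 3β-hydroxy-9α,11-epoxide F4. Excess dimethylsulfonium methylide (Me3SI, n-BuLi, THF, −10 °C → rt) attacks C11 and eliminates to the one-carbon-homologated tertiary allylic alcohol, the 9β-vinyl-3β,9α-diol F5. Hydroboration with excess 9-BBN in THF gives the B-alkyl-9-BBN adduct F6, used without isolation. B-alkyl Suzuki–Miyaura coupling with commercial 3-bromofuran-2(5H)-one (Pd(dppf)Cl2, AsPh3, K3PO4, DMF/H2O, rt) forms the C12–C13 bond and gives the 3β,9α-diol butenolide F7. Acetylation of the secondary 3β-hydroxyl (Ac2O, pyridine, DMAP; the tertiary 9α-OH is inert) gives 14.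

Step 3 (Birch reductive double methylation). The C8 methylation may be incomplete, O-methylation or over-reduction may occur, and the ring-fusion selectivity could erode. The fallback avoids dissolving metal; it sets out from 5 and comes back at 7. The β-keto ester is first C-methylated under mild conditions (K2CO3, MeI, acetone, reflux) to the C8-methyl keto ester enone F1, whose C9 ketone now has no α-hydrogen. Deconjugative α-methylation of the enone (KOtBu, MeI, t-BuOH/THF) then gives the 4,4-dimethyl-Δ5(6)-3-ketone F2. Hydrogenation (H2, Pd/C, EtOAc/AcOH) adds hydrogen to C5 from the α face, the β face being screened by the C10 and 4β methyls, and gives the trans-fused 7.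

Step 5 (Wittig on the hindered C9 ketone). The ketone is flanked by a quaternary carbon and a methyl-bearing methine and may only enolise. The fallback replaces ylide olefination by addition/elimination; it sets out from 9 and comes back at 10. The non-basic organocerium reagent from Me3SiCH2Li and CeCl3 (3 equiv, THF, −78 °C) adds to the ketone to give the β-hydroxysilane F3, and Peterson elimination (KH, THF, 50 °C) gives the exocyclic alkene 10 regiospecifically.

Further compounds
F1 | step 3 | ethyl (8aS)-2,5,8a-trimethyl-1,6-dioxo-1,2,3,4,6,7,8,8a-octahydronaphthalene-2-carboxylate (C8 epimers) | O=C1CC[C@@]2(C)C(=C1C)CCC(C)(C(=O)OCC)C2=O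
F2 | step 3 | ethyl (8aS)-2,5,5,8a-tetramethyl-1,6-dioxo-1,2,3,5,6,7,8,8a-octahydronaphthalene-2-carboxylate (C8 epimers) | O=C1CC[C@@]2(C)C(=CCC(C)(C(=O)OCC)C2=O)C1(C)C
F3 | step 5 | 3β,9β-dihydroxy-9α-(trimethylsilylmethyl) decalin (β-hydroxysilane from 9) | O[C@H]1CC[C@@]2(C)[C@@H](CC[C@@H](C)[C@@]2(O)C[Si](C)(C)C)C1(C)C
F4 | step 7 | 3β-hydroxy-9α,11-spiro-epoxide (deacetyl 12) | O[C@H]1CC[C@@]2(C)[C@@H](CC[C@@H](C)[C@]2(O3)C3)C1(C)C
F5 | step 7 | 9β-vinyl-3β,9α-diol | O[C@H]1CC[C@@]2(C)[C@@H](CC[C@@H](C)[C@]2(O)C=C)C1(C)C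
F6 | step 7 | B-alkyl-9-BBN adduct of F5 (boron on C12) | O[C@H]1CC[C@@]2(C)[C@@H](CC[C@@H](C)[C@]2(O)CCB2C3CCCC2CCC3)C1(C)C
F7 | step 7 | 3β,9α-diol butenolide (deacetyl 14) | O[C@H]1CC[C@@]2(C)[C@@H](CC[C@@H](C)[C@]2(O)CCC2=CCOC2=O)C1(C)C
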